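Which flask holds the most target after 50 h: dusk, autumn or midnight? All three receive the same charges and differ in what is fed.

| setting | zeta | theta | beta | dusk | autumn | midnight |
|---|---|---|---|---|---|---|
| starting material | 0.050 M | 0.034 M | 0.075 M | 0.050 M | 0.050 M (fed, over 30 h) | 0.050 M |
| partner | 0.060 M | 0.060 M | 0.060 M | 0.0600 M | 0.0600 M | 0.0600 M (fed, over 30 h) |
| capture agent | 0.015 M | 0.015 M | 0.015 M | 0.0150 M | 0.0150 M | 0.0150 M |
| remark | run made earlier | run made earlier | run made earlier | everything together at the start | all else is in the flask from the start; the feed brings no volume worth counting | all else is in the flask from the start; the feed brings no volume worth counting |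
| time |  |  |  | 50 h | 50 h | 50 h |

| zeta: time / h | zeta: target / % | theta: time / h | theta: target / % | beta: time / h | beta: target / % |
|---|---|---|---|---|---|
| 4.00 | 20.2 | 4.00 | 20.6 | 12.0 | 50.6 |
| 10.0 | 50.3 | 10.0 | 53.9 | 25.0 | 65.0 |
| 20.0 | 71.6 | 20.0 | 78.6 | 40.0 | 68.3 |
| 48.0 | 83.6 | 48.0 | 90.2 | 48.0 | 68.9 |

(scatter of a reading: 0.5 percentage points)
1. the flask with the highest amount of target, in percent of the starting material charged ("all alike" if they lie within 1.5 percentage points) (dusk / autumn / midnight / all alike)
2. final target, as a percentage of the starting material charged, in dusk
3. final target, as a percentage of the starting material charged, in autumn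
4. final target, as a percentage of the starting material charged, in midnight
- a species is counted by the starting material in it: one side product counts as two
- the earlier runs were read with a standard deviation of 0.5 percentage points
- steps thought possible: starting material -> open intermediate; open intermediate + second intermediate -> target; partner -> second intermediate; 2 second intermediate -> homo product; open intermediate + capture agent -> trapped intermediate; starting material + open intermediate -> side product

Each target takes one second intermediate, and that comes from one partner.

1. First instants. At 4.00 h the zeta run holds 20.2 % target and the theta run 20.6 %. The percentage barely moves with the charge, as a first-order opening of starting material would have it.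

2. Middle. At 20.0 h theta, with the smaller charge, holds more target than zeta, 78.6 % against 71.6 %. Open intermediate now has competitors for it: second intermediate, capture agent and starting material.

3. End. The readings of the beta run nearly stop rising, going from 68.3 % at 40.0 h to 68.9 % at 48.0 h. That reading is 0.0517 M of target from 0.060 M of partner, a share of 86.1 %.

4. The crossing. With 0.0600 M of partner against 0.050 M of starting material, the count for dusk comes to 103 %: its partner cover, the target in percent of the starting material charged that its partner pays for at the share read from beta. Reckoned at that share, cover reaches unity at a charge of 0.0517 M; above that charge partner, by this count, is the limiting reagent. Dusk lies just below that charge.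

5. The reckoning. Dusk repeats zeta, so it should end a little above 83.6 %. Autumn's last feed has 20.0 h to react, and zeta stood at 71.6 % after the same time. Meanwhile its second intermediate can wait and turn into homo product. In midnight, open intermediate waits for fed partner. This reckoning puts dusk first and gives no figure for the fed flasks.

The forecast also names dusk, with 84 %, 80 % and 60 % for dusk, autumn and midnight, noting of autumn that “much of its material arrives late”.

The flasks give 84.5 % in dusk, 72.2 % in autumn and 77.6 % in midnight.

    starting material → open intermediate (k = 0.170 h⁻¹)
    open intermediate + second intermediate → target (k = 5.20 M⁻¹ h⁻¹)
    partner → second intermediate (k = 2.20 h⁻¹)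
    2 second intermediate → homo product (k = 0.200 M⁻¹ h⁻¹)
    open intermediate + capture agent → trapped intermediate (k = 0.750 M⁻¹ h⁻¹)
    starting material + open intermediate → side product (k = 0.500 M⁻¹ h⁻¹)

Dusk's 84.5 % stands below its cover of 103 %, with 0.00772 M of second intermediate present at 50.0 h, while the neighbour charged with 0.20 M of starting material has a cover of 25.8 % and holds 28.5 %, its second intermediate at 2.17 × 10⁻¹⁰ M. In dusk, starting material has a half-life of 4.1 h by its opening step alone, but open intermediate has one of 17 h by its step to target at the asked time; at 50.0 h open intermediate stands at 3.02 % in dusk and 15.7 % in autumn.

(The readings are simulated for substances that don't exist; noise was put on by code.)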